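In the first seconds partner B meets both substrate and partner A, so start by counting turnovers: rate constant times charged concentration times time.

substrate 1.1 M; partner A 0.700 equiv; partner B 1.80 equiv; time 40 s

    substrate + partner B → open intermediate (k1 = 0.016 /M/s)
    partner B + partner A → second intermediate (k2 = 0.15 /M/s)
    open intermediate + second intermediate → target (k3 = 1.3 /M/s)
    2 second intermediate → homo product (k4 = 0.30 /M/s)
    crystals ⇌ target, rate k5*(cs5 - [target]) while solid is left; crystals form when [target] > cs5 (cs5 = 0.49 M, k5 = 1.5 /s)

- target and crystals together at 40 s, in percent of the substrate charged
- the change that raises the amount of target and crystals together at 40 s, in percent of the substrate charged most ("none" if none brings more than 2 percentage points) (south-east / south / north-east / north / none)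
- amount of target and crystals together at 40 s, in percent of the substrate charged, after north

- south-east: doubling the solubility in step 5, all else as stated
- south: doubling the amount of partner A, all else as stated
- north-east: doubling the amount of partner B, all else as stated
- north: doubling the dissolution coefficient of step 5, all else as stated

You charge [partner B] = 1.98 M and [partner A] = 0.770 M. Now climb the ladder. The top rung is partner A, with a half-life of 2.33 s at charged partner B, which gives 11.9 turnovers in 40 s. Next comes partner B at 6.0 s. The bottom rung is substrate at 22 s, with 1.27 turnovers. So at the start second intermediate is made 6.6 times as fast as open intermediate, and it has to wait for its partner.

While it waits it has two exits. It can be captured by open intermediate, which at the charged concentrations arrives at 0.0348 M/s, or it can pair into homo product. Set the pairing rate equal to that supply and you get the crossover level, the [second intermediate] at which the two exits run equally fast: 0.241 M. Above it pairing wins, below it capture wins.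

Partner A, the limiting reagent, allows 70.0%, but its charge is 3.20 times the level. I therefore count what lies below the level as reaching target and commit to a rough 21.9%. Step 5 merely moves target between two forms counted together, so north and south-east should give nothing. Doubling partner B lifts the level to 0.341 M, while doubling partner A leaves it in place and adds excess, so I choose north-east.

The forecast stands above my estimate: 30% (27% to 33%), north-east, and 30% after north, with the ground that “Doubling B speeds open-intermediate formation”.

The simulation gives 30.1%, north-east with 4.1 percentage points, and 30.1% after north, so the forecast held. The low solubility of target makes no difference here: crystals stand at 0% at 40.0 s.

The neighbour flask with 0.170 equiv of partner A has the same charged substrate and partner B, so it keeps the level of 0.241 M, and its charge of 0.187 M of partner A starts below that level. The reckoning therefore puts capture ahead from the outset. That neighbour flask ends with target at 13.9%, which is 82.0% of its partner A charge, against 43.0% in the flask.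

The rate constants are made up; what happens was integrated by code.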